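The readings were computed on assumed constants, noise included.

Which of Monday's and Friday's flasks ends with the longer chains, and how long are they?

the same everywhere: J 5 mol%; X 0.26 mM

| flask | D | remark | time |
|---|---|---|---|
| beta | 15 mM | run made earlier |  |
| epsilon | 28 mM | run made earlier |  |
| gamma | 53 mM | run made earlier |  |
| Monday's | 13 mM |  | 5.0 h |
| Friday's | 50 mM |  | 5.0 h |

| run | time / h | L / % | D / % |
|---|---|---|---|
| beta | 0.200 | 1.3 | 98.7 |
| beta | 0.417 | 0.9 | 98.8 |
| beta | 0.667 | 0.5 | 97.3 |
| beta | 1.33 | 8.7 | 92.1 |
| beta | 2.50 | 22.7 | 78.3 |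
| epsilon | 0.200 | 1.6 | 99.9 |
| epsilon | 0.417 | 3.5 | 96.3 |
| epsilon | 0.667 | 6.0 | 95.8 |
| epsilon | 1.33 | 17.0 | 82.7 |
| epsilon | 2.50 | 43.0 | 55.3 |
| gamma | 0.200 | 1.7 | 98.1 |
| gamma | 0.417 | 5.6 | 94.9 |
| gamma | 0.667 | 11.4 | 90.1 |
| gamma | 1.33 | 33.5 | 67.0 |
| gamma | 2.50 | 70.9 | 30.2 |

(readings scatter by 1 percentage point)

* which of the two ends with the longer chains by the average number of monomer units in a chain (chains begun, living or dead) ("neither" if they lie within 10%) (Monday's / Friday's / neither)
* average number of monomer units in a chain (chains begun, living or dead) at the end, Monday's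
* average number of monomer units in a chain (chains begun, living or dead) at the end, Friday's

- the average divides the monomer in chains by the number of chains begun, living and dead together
- the earlier runs were read with a standard deviation of 1 percentage point
- steps thought possible: J -> Q; D + Q -> G + L; Q + X -> Z; D + G -> L + G
- the earlier runs do not show the number of chains; that part of a forecast is a guess

Length is monomer in chains over chains begun, so we need both. We take D to be lost in a pseudo-first-order way, at a pace proportional to G. Two extreme flasks can be solved at once, each with J and D fully reacted. If X took no Q, chains would equal J charged, and the length would be 20.0 in both flasks. If X took Q first, chains would equal the spare initiator, 0.390 mM on Monday's, meaning J charged less X charged, and 2.24 mM on Friday's. The lengths would then be 33.3 and 22.3.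

The readings lean to the second extreme. The logarithmic fall of D at the last reading, per spare initiator, is 0.499 mM⁻¹ in beta and 0.501 mM⁻¹ in gamma. Per J charged, the two part: 0.326 mM⁻¹ against 0.452 mM⁻¹.

Gamma's fall steepens with time, and carried from 2.50 h to 5.0 h its trend multiplies the fall by 3.33. That puts L at 47.8% on Monday's and 97.6% on Friday's. With the spare initiator as chains, we commit to 15.9 and 21.8. Our figure for Monday's lies below both extremes, and it counts 52.2% of the D as unreacted.

The forecast says Friday's, with 13.5 and 21, and of the chains it says: “The chain count is then about J − X.” Its lengths stand below ours.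

The flask gives Friday's, with 17.6 for Monday's and 25.6 for Friday's. G stands at 0.346 mM on Monday's and 1.90 mM on Friday's, less than the spare initiator of 0.390 mM and 2.24 mM.

    J → Q (k = 0.00730 min⁻¹)
    D + Q → G + L (k = 21.0 L mol⁻¹ min⁻¹)
    Q + X → Z (k = 1400 L mol⁻¹ min⁻¹)
    D + G → L + G, rate k4*[G]*[D] (k = 9.30 L mol⁻¹ min⁻¹)

The neighbour follows Friday's recipe with 120 mM of D. Its spare initiator is 5.74 mM, and with D at 0% that reckons to a length of 20.9. That flask gives 28.7, its spare initiator standing as G 4.18 mM, Q 0.885 mM and unreacted J 0.672 mM.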